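The numbers of this flask were chosen freely; no experiment stands behind them.

Slowness marks these flasks. At Sunday's charges the electrophile has a half-life of 23.1 h by the making of product, while the nucleophile's forward step into dormant form has a half-life of 3.30 h.

| setting | Tuesday's | Sunday's | Wednesday's |
|---|---|---|---|
| electrophile | 0.15 M | 0.15 M | 0.15 M |
| nucleophile | 1.20 M | 0.300 M | 0.600 M |
| time | 30 h | 30 h | 30 h |

    nucleophile + product ⇌ idle adduct, settled at all times (K1 = 4.2 L mol⁻¹)
    nucleophile ⇌ dormant form (K2 = 0.82, k2 = 0.21 h⁻¹)
    nucleophile + acid set free ⇌ protonated nucleophile, settled at all times (K3 = 840 L mol⁻¹)
    electrophile + nucleophile → acid set free + product (k4 = 0.10 L mol⁻¹ h⁻¹)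

- amounts and yields of product count idle adduct too
- run time (Tuesday's): 30 h

- part of the electrophile that has reacted at the end, Tuesday's
- part of the electrophile that has reacted at the end, Sunday's
- part of the electrophile that has reacted at the end, Wednesday's
- what raising the concentration of nucleophile from its lowest to its highest value here does to the part of the electrophile that has reacted (changes below 5 percentage points count as none) (it falls / it rises / no change)

A slow step like this is counted here in logarithms. The natural logarithm of c(electrophile) falls at 0.10 L mol⁻¹ h⁻¹ times c(nucleophile), and 2.3 natural units make one power of ten.

First comes the main step by itself, with c(nucleophile) held at Tuesday's charge, the pseudo-first-order case. That count gives 1.57 decades, or 97.3% reacted.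

Next comes the dormant form. Its balance with the nucleophile relaxes in about 2.15 h, so this count takes the free level as the charge over 1.82. Tuesday's falls to 0.860 decades and 86.2%.

Then comes the rest. Each turnover consumes one nucleophile, and the acid set free takes a second, since 840 L mol⁻¹ times the free level is 554. The idle adduct takes a further share, which brings the cost to 2.73 nucleophiles per turnover, reckoned at the early free level. The turnover of the layer before is 0.129 M. The mean level therefore loses 0.5 of cost times turnover before the division, which leaves 0.562 M.

Tuesday's then stands at 0.733 decades of electrophile, the rate constant times the mean c(nucleophile) times the time, over 2.3. That counts as 81.5% reacted.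

The same count gives Sunday's 0.164 decades and 31.4%. It gives Wednesday's 0.343 decades and 54.6%. By this reckoning the part reacted rises with the charge of nucleophile.

The forecast gives 82% (78% to 86%) for Tuesday's, 34% (30% to 38%) for Sunday's and 57% (52% to 62%) for Wednesday's, and says it rises. For Sunday's it stands a little above the hand count. Its ground: “The free nucleophile therefore falls fast, especially at the lowest loading”.

The simulation gives 81.6% for Tuesday's, 33.0% for Sunday's and 55.6% for Wednesday's, and the part reacted changes by 49 percentage points: it rises.

Tuesday's result of 81.6% is worth 0.736 decades, and Sunday's 33.0% is worth 0.174. The main reason for that gap is the difference in concentration of nucleophile: with Sunday's concentration, Tuesday's run gives 33.0% instead of 81.6%. A flask like Wednesday's with 2.4 M of nucleophile counts 1.57 decades, or 97.3% reacted. The simulation gives it 97.3%.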